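The 27-membered lactone ring is a featureless polymethylene loop, so it is cut at the C4–C5 methylene–methylene bond. This bond divides a four-carbon acyl unit (C1–C4) from the C22 chain (C5–C26) that ends at the ring oxygen. Both carbons are placed at the same, electrophilic polarity as primary bromides. A nickel-catalysed reductive cross-electrophile coupling under pseudo-high dilution joins them directly, closing the saturated macrocycle in one operation with no activating group to remove. The precursor is the open-chain α,ω-dibromide 22-bromodocosyl 4-bromobutanoate, made in two steps from docosane-1,22-diol and 4-bromobutanoyl chloride.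

Key step: step 3

Remark: docosane-1,22-diol is taken as a catalogue compound; if it were not, LiAlH4 reduction of commercial dimethyl docosanedioate would supply it. The target has no stereocentre.

Step 1
Reactants: 1 docosane-1,22-diol
Product: 2 22-bromodocosan-1-ol
Conditions: 48% aq HBr (1.2 equiv), toluene, reflux
Reagents that add atoms: hydrogen bromide, Br
Why: SN2 substitution of one protonated primary hydroxyl by bromide; mono-selectivity is expected because the bromo alcohol passes into the toluene phase, where aggregation shields its remaining hydroxyl from the aqueous acid.

Step 2
Reactants: 2 22-bromodocosan-1-ol; 3 4-bromobutanoyl chloride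
Product: 4 22-bromodocosyl 4-bromobutanoate
Conditions: pyridine (1.5 equiv), CH2Cl2, 0 °C to rt
Reagents that add atoms: 4-bromobutanoyl chloride (3), O=C(Cl)CCCBr
Why: Nucleophilic acyl substitution (acylation of a primary alcohol by an acyl chloride with pyridine as HCl scavenger); the primary bromides should not quaternise pyridine appreciably at this temperature.

Step 3
Reactants: 4 22-bromodocosyl 4-bromobutanoate
Product: 5 26-hexacosanolide
Conditions: NiCl2·glyme (20 mol%), 4,4′,4″-tri-tert-butyl-2,2′:6′,2″-terpyridine (20 mol%), Mn powder (4 equiv), DMA/PhH 4:1, 50 °C, 4 added by syringe pump over 24 h (final 3 mM)
Reagents that add atoms: none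
Why: Proposed new method: a low-valent terpyridine–nickel species activates one primary C–Br bond of 4 to give an alkylnickel, which abstracts the bromine atom at the other chain end; the primary radical is recaptured at the same nickel centre, the dialkylnickel(III) reductively eliminates the C4–C5 bond, and manganese returns the nickel bromide to its active state. The closest known reaction type is the nickel-catalysed reductive coupling of two unactivated primary alkyl bromides (4-bromobutanoate esters included) and its intramolecular form, the reductive cyclisation of α,ω-dihalides to five- and six-membered carbocycles; closure of a large ring in this way has not been shown. The ring closes end-to-end as a strain-free 27-membered macrocycle through a 28-membered nickelacycle, a mode on which the stereoelectronic rules for small-ring closure place no constraint. No stereocentre is formed. The step needs intramolecular coupling to outrun oligomerisation, hydrodehalogenation and β-hydride elimination; slow addition keeps free substrate far below the effective molarity of a strain-free large ring, the catalyst stays in excess over the instantaneous substrate so that radical capture by nickel outruns hydrogen abstraction, and the two termini are unhindered primary bromides of equal reactivity, so no cross-selectivity is required. The ester and the saturated chain are inert to the catalyst and to manganese.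

Compound list
1 | docosane-1,22-diol | OCCCCCCCCCCCCCCCCCCCCCCO | starting material
2 | 22-bromodocosan-1-ol | OCCCCCCCCCCCCCCCCCCCCCCBr | intermediate
3 | 4-bromobutanoyl chloride | O=C(Cl)CCCBr | starting material
4 | 22-bromodocosyl 4-bromobutanoate | O=C(CCCBr)OCCCCCCCCCCCCCCCCCCCCCCBr | intermediate
5 | 26-hexacosanolide (oxacycloheptacosan-2-one) | O=C1CCCCCCCCCCCCCCCCCCCCCCCCCO1 | target

Total step count: 3
Longest linear sequence: 3 steps (1 → 2 → 4 → 5)

Steps most likely to fail

Step 3 (proposed new method). The risk is intermolecular coupling to linear and cyclic oligomers, together with reduction or β-hydride elimination of the alkylnickel before the far chain end is engaged. The fallback sets out from 2, uses known chemistry only, and keeps ring closure at C4–C5, made as a double bond by ring-closing olefin metathesis. Heating 2 with PPh3 in acetonitrile should give (22-hydroxydocosyl)triphenylphosphonium bromide F1. Double deprotonation (n-BuLi, 2.1 equiv, THF) and Wittig methylenation with paraformaldehyde should give tricos-22-en-1-ol F2. Steglich esterification with pent-4-enoic acid (DCC, cat. DMAP, CH2Cl2) should give tricos-22-en-1-yl pent-4-enoate F3. Ring-closing metathesis with the second-generation ruthenium benzylidene catalyst (2 mM, CH2Cl2, reflux) should give hexacos-4-en-26-olide F4 as an E/Z mixture. Hydrogenation (H2, Pd/C, EtOAc) should remove the alkene and come back to the route at 5.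

Step 1. The risk is poor mono-selectivity: over-bromination to the dibromide alongside unreacted diol, with a difficult separation of three waxy, poorly soluble components. The fallback sets out from 1 and desymmetrises by protection instead. Monosilylation (TBSCl, 1 equiv, imidazole, THF/DMF, excess diol recovered by filtration) should give 22-[(tert-butyldimethylsilyl)oxy]docosan-1-ol F5. Appel bromination (CBr4, PPh3, CH2Cl2) should give (22-bromodocosyl)oxy(tert-butyl)dimethylsilane F6. Acidic desilylation (cat. p-TsOH, MeOH/THF) should come back to the route at 2.

Step 2. The risk is N-alkylation of pyridine by the primary bromides and loss of the acyl chloride through ketene formation or cyclisation, leaving incomplete acylation of a poorly soluble alcohol. The fallback sets out from 2 and installs the second bromide only after the ester bond is made. Steglich esterification with but-3-enoic acid (DCC, cat. DMAP, CH2Cl2, 0 °C) should give 22-bromodocosyl but-3-enoate F7. Radical anti-Markovnikov hydrobromination of the terminal alkene (HBr gas, dibenzoyl peroxide, hexane, 0 °C) should come back to the route at 4.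

Further compounds
F1 | step 3 | (22-hydroxydocosyl)triphenylphosphonium bromide | OCCCCCCCCCCCCCCCCCCCCCC[P+](c1ccccc1)(c1ccccc1)c1ccccc1.[Br-]
F2 | step 3 | tricos-22-en-1-ol | OCCCCCCCCCCCCCCCCCCCCCC=C
F3 | step 3 | tricos-22-en-1-yl pent-4-enoate | C=CCCC(=O)OCCCCCCCCCCCCCCCCCCCCCC=C
F4 | step 3 | hexacos-4-en-26-olide (E/Z mixture, geometry not defined) | O=C1CCC=CCCCCCCCCCCCCCCCCCCCCCO1
F5 | step 1 | 22-[(tert-butyldimethylsilyl)oxy]docosan-1-ol | CC(C)(C)[Si](C)(C)OCCCCCCCCCCCCCCCCCCCCCCO
F6 | step 1 | (22-bromodocosyl)oxy(tert-butyl)dimethylsilane | CC(C)(C)[Si](C)(C)OCCCCCCCCCCCCCCCCCCCCCCBr
F7 | step 2 | 22-bromodocosyl but-3-enoate | C=CCC(=O)OCCCCCCCCCCCCCCCCCCCCCCBr
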